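**Strategy.** The route rests on disconnecting the C2–C3 bond of the pyran ring. C2 is a tertiary ether carbon on O1, so its C–H precursor is hydridic, and it is the sixth atom from C3 once C4 is an aryl ketone carbon on C4a. A rhodium carbenoid generated at C3 from a diazomethyl ketone inserts into this C2–H bond of an (S)-sec-alkyl aryl ether with retention. This closes the pyranone ring and turns a carbinol stereocentre set by ketone reduction into the quaternary C2 in one operation. The precursor is an open-chain aryl ether that already carries the complete trienoate side chain and an ortho diazoacetyl group.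

Key step: step 10

Assumption: (E)-geranylacetone of high isomeric purity and an (R)-selective alcohol dehydrogenase preparation are taken as purchasable; C2 of the target is (S).

**Step 1**
Reactants: 1 2,3-dimethylbenzene-1,4-diol
Product: 2 1-(2,5-dihydroxy-3,4-dimethylphenyl)ethan-1-one
Conditions: AcOH, BF3·OEt2, 110 °C
Reagents that add atoms: acetic acid, CC(=O)O
Why: Friedel–Crafts acylation (O-acylation then Fries rearrangement) should give one ketone because the two free ring positions of 1 are equivalent.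

**Step 2**
Reactants: 2 1-(2,5-dihydroxy-3,4-dimethylphenyl)ethan-1-one
Product: 3 1-[5-(tert-butyldimethylsilyloxy)-2-hydroxy-3,4-dimethylphenyl]ethan-1-one
Conditions: TBSCl, imidazole, DMF, 0 °C
Reagents that add atoms: tert-butyldimethylsilyl chloride, CC(C)(C)[Si](C)(C)Cl
Why: Selective silylation should take the free C5 hydroxyl, since the C2 hydroxyl is hydrogen-bonded to the carbonyl group and flanked by a methyl group.

**Step 3**
Reactants: 4 (E)-geranylacetone [(E)-6,10-dimethylundeca-5,9-dien-2-one]
Product: 6 racemic (E)-8-(3,3-dimethyloxiran-2-yl)-6-methyloct-5-en-2-one, via bromohydrin 5 (not isolated)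
Conditions: NBS, THF/H2O, 0 °C; then K2CO3, MeOH, rt
Reagents that add atoms: water, O (epoxide oxygen); N-bromosuccinimide, O=C1CCC(=O)N1Br (bromine kept only in 5)
Why: Bromohydrin formation in aqueous THF should favour the terminal alkene, as is usual for polyprenyl chains, and base then closes the epoxide by intramolecular Williamson displacement; the new stereocentre is racemic and is destroyed in step 4.

**Step 4**
Reactants: 6 racemic (E)-8-(3,3-dimethyloxiran-2-yl)-6-methyloct-5-en-2-one
Product: 7 (E)-4-methyl-8-oxonon-4-enal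
Conditions: H5IO6, THF/Et2O, 0 °C
Reagents that add atoms: none
Why: Periodic acid opens the epoxide to the diol and cleaves it (Malaprade-type glycol cleavage) to the aldehyde and acetone without touching the ketone or the trisubstituted alkene.

**Step 5**
Reactants: 8 5-bromo-2-methylpent-2-ene; 9 methyl (triphenyl-λ5-phosphanylidene)acetate
Product: 11 methyl 6-methyl-2-(triphenyl-λ5-phosphanylidene)hept-5-enoate, via phosphonium bromide 10 (not isolated)
Conditions: MeCN, reflux; then CH2Cl2, 1 M aq. NaOH, 0 °C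
Reagents that add atoms: none
Why: C-alkylation of the stabilised ylide by the primary bromide (SN2) gives the α-substituted phosphonium salt, which hydroxide deprotonates to the new stabilised ylide.

**Step 6**
Reactants: 7 (E)-4-methyl-8-oxonon-4-enal; 11 methyl 6-methyl-2-(triphenyl-λ5-phosphanylidene)hept-5-enoate
Product: 12 methyl (2E,6E)-6-methyl-2-(4-methylpent-3-en-1-yl)-10-oxoundeca-2,6-dienoate
Conditions: toluene, 80 °C
Reagents that add atoms: none
Why: Wittig olefination with an α-branched stabilised ylide should react only at the aldehyde and give the (E)-enoate (ester trans to the chain) under thermodynamic control of oxaphosphetane formation.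

**Step 7**
Reactants: 12 methyl (2E,6E)-6-methyl-2-(4-methylpent-3-en-1-yl)-10-oxoundeca-2,6-dienoate
Product: 13 methyl (2E,6E,10R)-10-hydroxy-6-methyl-2-(4-methylpent-3-en-1-yl)undeca-2,6-dienoate
Conditions: (R)-selective alcohol dehydrogenase (Lactobacillus kefir type), NADP+ (cat.), MgCl2, iPrOH/phosphate buffer pH 7, 30 °C
Reagents that add atoms: none
Why: Biocatalytic ketone reduction with cofactor recycling by propan-2-ol should deliver hydride to the si face of the methyl ketone, setting the (R)-carbinol centre under enzyme control and leaving the enoate untouched.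

**Step 8**
Reactants: 13 methyl (2E,6E,10R)-10-hydroxy-6-methyl-2-(4-methylpent-3-en-1-yl)undeca-2,6-dienoate; 3 1-[5-(tert-butyldimethylsilyloxy)-2-hydroxy-3,4-dimethylphenyl]ethan-1-one
Product: 14 methyl (2E,6E,10S)-10-[2-acetyl-4-(tert-butyldimethylsilyloxy)-5,6-dimethylphenoxy]-6-methyl-2-(4-methylpent-3-en-1-yl)undeca-2,6-dienoate
Conditions: PPh3, DIAD, toluene, 0 °C to rt
Reagents that add atoms: none
Why: Mitsunobu etherification with the acidic ortho-acyl phenol should proceed by SN2 displacement of the oxyphosphonium group, so the (R)-alcohol gives the (S)-aryl ether by inversion.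

**Step 9**
Reactants: 14 methyl (2E,6E,10S)-10-[2-acetyl-4-(tert-butyldimethylsilyloxy)-5,6-dimethylphenoxy]-6-methyl-2-(4-methylpent-3-en-1-yl)undeca-2,6-dienoate
Product: 16 methyl (2E,6E,10S)-10-[4-(tert-butyldimethylsilyloxy)-2-(2-diazoacetyl)-5,6-dimethylphenoxy]-6-methyl-2-(4-methylpent-3-en-1-yl)undeca-2,6-dienoate, via trifluoroacetyl diketone 15 (not isolated)
Conditions: LiN(SiMe3)2, THF, −78 °C; CF3CO2CH2CF3; dilute HCl work-up; then MsN3, Et3N, H2O, MeCN, rt
Reagents that add atoms: methanesulfonyl azide, CS(=O)(=O)N=[N+]=[N-] (the two diazo nitrogens); 2,2,2-trifluoroethyl trifluoroacetate, O=C(OCC(F)(F)F)C(F)(F)F (trifluoroacetyl group kept only in 15)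
Why: Kinetic enolisation of the aryl methyl ketone and Claisen-type trifluoroacetylation activate it for Regitz diazo transfer, and retro-Claisen loss of the trifluoroacetyl group (detrifluoroacetylative diazo transfer) should give the diazomethyl ketone with the enoate and the stereocentre unaffected.

**Step 10**
Reactants: 16 methyl (2E,6E,10S)-10-[4-(tert-butyldimethylsilyloxy)-2-(2-diazoacetyl)-5,6-dimethylphenoxy]-6-methyl-2-(4-methylpent-3-en-1-yl)undeca-2,6-dienoate
Product: 17 methyl (2E,6E)-9-[(2S)-6-(tert-butyldimethylsilyloxy)-2,7,8-trimethyl-4-oxochroman-2-yl]-6-methyl-2-(4-methylpent-3-en-1-yl)nona-2,6-dienoate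
Conditions: Rh2(OAc)4 (1 mol %), CH2Cl2, 40 °C, slow addition of 16
Reagents that add atoms: none
Why: Rh2(OAc)4 decomposes the diazo ketone with loss of N2 to an electrophilic divalent-rhodium carbenoid at C3, which inserts through a concerted, asynchronous three-centre transition state into the tertiary C2–H bond that the lone pairs of O1 make hydridic. The closest known reaction type is the dirhodium-catalysed intramolecular C–H insertion of 2-alkoxyphenyl diazomethyl ketones that gives chroman-4-ones. The pyranone ring closes by 1,6-insertion through a six-membered cyclic transition state made of C3, C4, C4a, C8a, O1 and C2. The new quaternary stereocentre C2 is controlled by the existing (S)-ether centre, because insertion replaces H by C3 on the same face (retention), so (S)-16 should give (S)-17. The step needs site selectivity for C2–H over oxonium-ylide formation at O1, over cyclopropanation of the chain alkenes and over other C–H bonds. This is secured because the aryl ketone tether allows no five-membered insertion, C2–H is the only ether-activated tertiary C–H within reach, the alkenes could only be reached through rings of nine or more members, and the ether carries no allyl or benzyl group that would drive an ylide rearrangement.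

**Step 11**
Reactants: 17 methyl (2E,6E)-9-[(2S)-6-(tert-butyldimethylsilyloxy)-2,7,8-trimethyl-4-oxochroman-2-yl]-6-methyl-2-(4-methylpent-3-en-1-yl)nona-2,6-dienoate
Product: 18 methyl (2E,6E)-9-[(2S,4RS)-6-(tert-butyldimethylsilyloxy)-4-hydroxy-2,7,8-trimethylchroman-2-yl]-6-methyl-2-(4-methylpent-3-en-1-yl)nona-2,6-dienoate
Conditions: NaBH4, THF/MeOH, 0 °C
Reagents that add atoms: none
Why: Borohydride reduction should take the aryl ketone and leave the conjugated ester; the C4 epimer mixture is of no consequence because C4 becomes sp2 in step 12.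

**Step 12**
Reactants: 18 methyl (2E,6E)-9-[(2S,4RS)-6-(tert-butyldimethylsilyloxy)-4-hydroxy-2,7,8-trimethylchroman-2-yl]-6-methyl-2-(4-methylpent-3-en-1-yl)nona-2,6-dienoate
Product: 19 methyl (2E,6E)-9-[(2S)-6-(tert-butyldimethylsilyloxy)-2,7,8-trimethyl-2H-chromen-2-yl]-6-methyl-2-(4-methylpent-3-en-1-yl)nona-2,6-dienoate
Conditions: pTsOH·H2O (cat.), toluene, 60 °C
Reagents that add atoms: none
Why: Acid-catalysed E1 dehydration through the benzylic C4 cation, stabilised by the ortho oxygen O1, can only lose a proton from C3 and should give the C3=C4 alkene without touching C2.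

**Step 13**
Reactants: 19 methyl (2E,6E)-9-[(2S)-6-(tert-butyldimethylsilyloxy)-2,7,8-trimethyl-2H-chromen-2-yl]-6-methyl-2-(4-methylpent-3-en-1-yl)nona-2,6-dienoate
Product: 20 (2E,6E)-9-[(2S)-6-hydroxy-2,7,8-trimethyl-2H-chromen-2-yl]-6-methyl-2-(4-methylpent-3-en-1-yl)nona-2,6-dienoic acid (CNP0158414.1)
Conditions: LiOH, degassed THF/MeOH/H2O, 45 °C; then 1 M HCl to pH 3, 0 °C
Reagents that add atoms: lithium hydroxide, [Li+].[OH-] (one carboxyl oxygen)
Why: Saponification of the methyl ester and hydroxide cleavage of the aryl silyl ether should occur in the same operation, with air excluded to protect the electron-rich chromenol.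

**Compound list**
1 | 2,3-dimethylbenzene-1,4-diol | Cc1c(C)c(O)ccc1O | starting material
2 | 1-(2,5-dihydroxy-3,4-dimethylphenyl)ethan-1-one | CC(=O)c1cc(O)c(C)c(C)c1O | intermediate
3 | 1-[5-(tert-butyldimethylsilyloxy)-2-hydroxy-3,4-dimethylphenyl]ethan-1-one | CC(=O)c1cc(O[Si](C)(C)C(C)(C)C)c(C)c(C)c1O | intermediate
4 | (E)-geranylacetone, (E)-6,10-dimethylundeca-5,9-dien-2-one | CC(C)=CCC/C(C)=C/CCC(C)=O | starting material
5 | racemic (E)-9-bromo-10-hydroxy-6,10-dimethylundec-5-en-2-one | CC(C)(O)C(Br)CC/C(C)=C/CCC(C)=O | intermediate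
6 | racemic (E)-8-(3,3-dimethyloxiran-2-yl)-6-methyloct-5-en-2-one | CC1(C)OC1CC/C(C)=C/CCC(C)=O | intermediate
7 | (E)-4-methyl-8-oxonon-4-enal | O=CCC/C(C)=C/CCC(C)=O | intermediate
8 | 5-bromo-2-methylpent-2-ene | CC(C)=CCCBr | starting material
9 | methyl (triphenyl-λ5-phosphanylidene)acetate | COC(=O)C=P(c1ccccc1)(c1ccccc1)c1ccccc1 | starting material
10 | (1-methoxy-6-methyl-1-oxohept-5-en-2-yl)triphenylphosphonium bromide | COC(=O)C(CCC=C(C)C)[P+](c1ccccc1)(c1ccccc1)c1ccccc1.[Br-] | intermediate
11 | methyl 6-methyl-2-(triphenyl-λ5-phosphanylidene)hept-5-enoate | COC(=O)C(CCC=C(C)C)=P(c1ccccc1)(c1ccccc1)c1ccccc1 | intermediate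
12 | methyl (2E,6E)-6-methyl-2-(4-methylpent-3-en-1-yl)-10-oxoundeca-2,6-dienoate | CC(C)=CCC/C(=C\CC/C(C)=C/CCC(C)=O)C(=O)OC | intermediate
13 | methyl (2E,6E,10R)-10-hydroxy-6-methyl-2-(4-methylpent-3-en-1-yl)undeca-2,6-dienoate | CC(C)=CCC/C(=C\CC/C(C)=C/CC[C@@H](C)O)C(=O)OC | intermediate
14 | methyl (2E,6E,10S)-10-[2-acetyl-4-(tert-butyldimethylsilyloxy)-5,6-dimethylphenoxy]-6-methyl-2-(4-methylpent-3-en-1-yl)undeca-2,6-dienoate | CC(C)=CCC/C(=C\CC/C(C)=C/CC[C@H](C)Oc1c(C)c(C)c(O[Si](C)(C)C(C)(C)C)cc1C(C)=O)C(=O)OC | intermediate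
15 | methyl (2E,6E,10S)-10-[4-(tert-butyldimethylsilyloxy)-5,6-dimethyl-2-(4,4,4-trifluoro-3-oxobutanoyl)phenoxy]-6-methyl-2-(4-methylpent-3-en-1-yl)undeca-2,6-dienoate | CC(C)=CCC/C(=C\CC/C(C)=C/CC[C@H](C)Oc1c(C)c(C)c(O[Si](C)(C)C(C)(C)C)cc1C(=O)CC(=O)C(F)(F)F)C(=O)OC | intermediate
16 | methyl (2E,6E,10S)-10-[4-(tert-butyldimethylsilyloxy)-2-(2-diazoacetyl)-5,6-dimethylphenoxy]-6-methyl-2-(4-methylpent-3-en-1-yl)undeca-2,6-dienoate | CC(C)=CCC/C(=C\CC/C(C)=C/CC[C@H](C)Oc1c(C)c(C)c(O[Si](C)(C)C(C)(C)C)cc1C(=O)C=[N+]=[N-])C(=O)OC | intermediate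
17 | methyl (2E,6E)-9-[(2S)-6-(tert-butyldimethylsilyloxy)-2,7,8-trimethyl-4-oxochroman-2-yl]-6-methyl-2-(4-methylpent-3-en-1-yl)nona-2,6-dienoate | CC(C)=CCC/C(=C\CC/C(C)=C/CC[C@@]1(C)CC(=O)c2cc(O[Si](C)(C)C(C)(C)C)c(C)c(C)c2O1)C(=O)OC | intermediate
18 | methyl (2E,6E)-9-[(2S,4RS)-6-(tert-butyldimethylsilyloxy)-4-hydroxy-2,7,8-trimethylchroman-2-yl]-6-methyl-2-(4-methylpent-3-en-1-yl)nona-2,6-dienoate | CC(C)=CCC/C(=C\CC/C(C)=C/CC[C@@]1(C)CC(O)c2cc(O[Si](C)(C)C(C)(C)C)c(C)c(C)c2O1)C(=O)OC | intermediate
19 | methyl (2E,6E)-9-[(2S)-6-(tert-butyldimethylsilyloxy)-2,7,8-trimethyl-2H-chromen-2-yl]-6-methyl-2-(4-methylpent-3-en-1-yl)nona-2,6-dienoate | CC(C)=CCC/C(=C\CC/C(C)=C/CC[C@@]1(C)C=Cc2cc(O[Si](C)(C)C(C)(C)C)c(C)c(C)c2O1)C(=O)OC | intermediate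
20 | (2E,6E)-9-[(2S)-6-hydroxy-2,7,8-trimethyl-2H-chromen-2-yl]-6-methyl-2-(4-methylpent-3-en-1-yl)nona-2,6-dienoic acid | CC(C)=CCC/C(=C\CC/C(C)=C/CC[C@@]1(C)C=Cc2cc(O)c(C)c(C)c2O1)C(=O)O | target

**Totals.** Total step count: 13. Longest linear sequence: 10 steps (from 4 through steps 3, 4, 6, 7, 8, 9, 10, 11, 12 and 13).

**Steps most likely to fail**

Step 10. The carbenoid may be diverted from C–H insertion: attack at the lone pair of O1 would give an oxonium ylide that collapses by 1,2-shift or elimination, a chain alkene may be cyclopropanated, or a stepwise hydride-transfer pathway may erode the configuration at C2. The fallback sets out from 12 and 3 and returns at 17. A Kabbe condensation of ketone 12 with phenol 3 (pyrrolidine, toluene, 80 °C; enamine aldol condensation followed by oxa-Michael closure at O1–C2) should give the racemic chromanone F1. Preparative HPLC on a chiral stationary phase would then deliver 17 and leave the (R)-chromanone F2. This fallback closes the ring at O1–C2 rather than C2–C3.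

Step 8. The redox condensation may stall because the chelated, doubly ortho-substituted phenol is a poor nucleophile, and the activated secondary alcohol may then be lost by elimination. The fallback sets out from 13 and returns at 14. Alcohol 13 would be converted with MsCl and Et3N (CH2Cl2, 0 °C) into the (R)-mesylate F3, which the caesium phenoxide of 3 (Cs2CO3, dry MeCN, 60 °C) should displace with inversion to give 14.

Step 5. Alkylation of the weakly nucleophilic stabilised ylide by an unactivated primary bromide may be too slow, so that decomposition of the ylide on prolonged heating overtakes it. The fallback sets out from 8 and returns at 12. Bromide 8 would alkylate the sodium salt of trimethyl phosphonoacetate (NaH, DMSO, 50 °C) to the phosphonate F4. A Horner–Wadsworth–Emmons reaction of F4 with aldehyde 7 (NaH, THF, 0 °C) should then give 12 together with its (2Z)-isomer F5, which would be removed by chromatography.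

**Further compounds**
F1 | step 10 | racemic methyl (2E,6E)-9-[6-(tert-butyldimethylsilyloxy)-2,7,8-trimethyl-4-oxochroman-2-yl]-6-methyl-2-(4-methylpent-3-en-1-yl)nona-2,6-dienoate | CC(C)=CCC/C(=C\CC/C(C)=C/CCC1(C)CC(=O)c2cc(O[Si](C)(C)C(C)(C)C)c(C)c(C)c2O1)C(=O)OC
F2 | step 10 | methyl (2E,6E)-9-[(2R)-6-(tert-butyldimethylsilyloxy)-2,7,8-trimethyl-4-oxochroman-2-yl]-6-methyl-2-(4-methylpent-3-en-1-yl)nona-2,6-dienoate | CC(C)=CCC/C(=C\CC/C(C)=C/CC[C@]1(C)CC(=O)c2cc(O[Si](C)(C)C(C)(C)C)c(C)c(C)c2O1)C(=O)OC
F3 | step 8 | methyl (2E,6E,10R)-10-(methanesulfonyloxy)-6-methyl-2-(4-methylpent-3-en-1-yl)undeca-2,6-dienoate | CC(C)=CCC/C(=C\CC/C(C)=C/CC[C@@H](C)OS(C)(=O)=O)C(=O)OC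
F4 | step 5 | methyl 2-(dimethoxyphosphoryl)-6-methylhept-5-enoate | COC(=O)C(CCC=C(C)C)P(=O)(OC)OC
F5 | step 5 | methyl (2Z,6E)-6-methyl-2-(4-methylpent-3-en-1-yl)-10-oxoundeca-2,6-dienoate | CC(C)=CCC/C(=C/CC/C(C)=C/CCC(C)=O)C(=O)OC
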